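All runs are calculated for an exercise, and the scatter is random.

The late time asked about lies further out than the last reading of the midnight run, so I reach it by counting turnovers.

the same everywhere: substrate 0.39 M
- midnight: the very flask that is asked about, followed so far
- flask: time 2.5 h

midnight run (percent of the substrate charged)

| time / min | target / % | intermediate A / % |
|---|---|---|
| 2.00 | 0 | 0 |
| 4.00 | 1 | 4 |
| 6.00 | 0 | 4 |
| 10.0 | 0 | 10 |
| 15.0 | 0 | 10 |
| 25.0 | 3 | 17 |

(scatter of a reading: 1.5 percentage points)

* the state of affairs at 2.5 h: stopped, and by what, or still going (all of the substrate has reacted / forward and back rates have come level / it is still moving)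
* how much target there is at 2.5 h, in percent of the substrate charged
* how much intermediate A there is at 2.5 h, in percent of the substrate charged

- the reaction counts as stopped when no species that holds the substrate changes by six tenths of a point or more over the second half of the time

By 25.0 min the midnight run reads 17 % intermediate A and 3 % target, so about 20.0 % of the charge has left the substrate, which as a first-order loss is a read rate of 0.536 h⁻¹; at 2.5 h that makes 1.34 turnovers, a turnover count being that rate times the elapsed time.

I take the main step first, substrate to intermediate A. The fraction left is e to the minus count, 26.2 %, so intermediate A would hold 73.8 %, and since the substrate still falls by 25 percentage points over the second half of the time, I call the flask still moving.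

Then I add intermediate A to target, a consecutive scheme in which early target grows as half the product of both rates and the time squared. The target reading of 3 % carries the scatter, and the readings at 10.0 min and 15.0 min show 0 %, so I lean to that reading lowered to 1.50 %. That gives a second rate of 0.323 h⁻¹, a second count of 0.807, intermediate A 46.3 % and target 27.4 %.

As for the rest, I add no further step, since the target readings of the midnight run reach 3 % at most against a scatter of 1.5 points, and I hold my figures as estimates.

The forecast says it is still moving, with 30 % target and 38 % intermediate A, because “Substrate is still present and nothing suggests a plateau yet”, and my target lies below its figure while my intermediate A lies above.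

The flask gives it is still moving, with 19.6 % target and 43.5 % intermediate A.

    substrate → intermediate A (k = 1.33 × 10⁻⁴ s⁻¹)
    intermediate A ⇌ intermediate B (K = 2.32, k = 2.43 × 10⁻⁵ s⁻¹)
    intermediate A ⇌ target (K = 2.86, k = 7.66 × 10⁻⁵ s⁻¹)
    substrate → decomposition product (k = 5.29 × 10⁻⁷ s⁻¹)

At 2.5 h this flask keeps 30 % substrate, so its own count is 1.20 turnovers, fewer than my 1.34. Carried at the same rate to the neighbouring flask, the same charge read at 4.0 h, the count grows to 1.92 and leaves 14.7 % of the charge as substrate. That neighbouring flask holds 33.3 % target, 40.2 % intermediate A and 14.6 % substrate.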